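Target has to exist before it can be lost, so I took side product as a follow-up of target and treated selectivity, target over target plus side product, as a contest of two times.

| setting | north | north-east | green | ochre |
|---|---|---|---|---|
| substrate | 0.14 M | 0.22 M | 0.10 M | 0.10 M |
| partner | 2.5 equiv | 2.5 equiv | 2.50 equiv | 2.50 equiv |
| free catalyst | 1 mol% | 1 mol% | 1 mol% | 1 mol% |
| temperature | 105 °C | 118 °C | 110 °C | 125 °C |
| remark | run made earlier | run made earlier |  |  |
| time |  |  | 1.0 h | 1.0 h |

- north (time / min: target / %, side product / %): 6.00: 1, 1; 12.0: 2, 0; 20.0: 9, 0; 25.0: 8, 0; 30.0: 8, 0; 40.0: 14, 3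
- north-east (time / min: target / %, side product / %): 3.00: 3, 0; 5.00: 6, 0; 8.00: 8, 1; 12.0: 13, 1; 20.0: 16, 2; 40.0: 36, 2

(scatter of a reading: 1.5 percentage points)

- the flask with the highest share of target in all that became target or side product ("all alike" if they lie within 1.5 percentage points) (green / ochre / all alike)
- share of target in all that became target or side product, green
- share of target in all that became target or side product, ochre

The first time is the run time t. The second is τ, the lifetime of target against this loss at the end of a run. I assumed that target meets a second species growing along with it, so τ goes as 1/(c p), with c the starting substrate and p the fraction turned to target. With p rising about linearly, side product V over target P sums to t/(3τ). The last north-east reading gave τ = tP/(3V) = 240 min, a rough value, since its 2% of side product carries a scatter of 1.5 percentage points.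

Reading each last target as first-order in substrate, I got k = 0.00377 min⁻¹ at 105 °C and 0.0112 min⁻¹ at 118 °C, ignoring the change in concentration. Interpolating ln k between the two runs gave 0.00572 min⁻¹ for green, and extrapolating the same line past the hotter run gave 0.0200 min⁻¹ for ochre, so p = 29.1% for green and, as an extrapolated estimate, 69.9% for ochre. North showed no usable side-product trend, so I assumed τ shortens in proportion to k. That put τ at 1280 min in green and 152 min in ochre, shorter by a factor of 8.42, a ratio free of the rough reading. My selectivities were 98.5% for green and 88.3% for ochre.

The forecast said all alike, with 92% and 91.5%, holding that “The data show no clear temperature effect on selectivity”, whereas I expected green.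

The flasks gave green as the higher, with 98.6% in green and 90.0% in ochre.

    partner + free catalyst ⇌ catalyst intermediate A (K = 12.0 M⁻¹, k = 0.433 M⁻¹ s⁻¹, Ea = 71.0 kJ mol⁻¹, ΔH = 3.00 kJ mol⁻¹)
    substrate + catalyst intermediate A ⇌ catalyst intermediate B (K = 59.0 M⁻¹, k = 0.418 M⁻¹ s⁻¹, Ea = 77.0 kJ mol⁻¹, ΔH = −55.0 kJ mol⁻¹)
    catalyst intermediate B ⇌ by-product + catalyst intermediate C (K = 0.766 M, k = 0.0341 s⁻¹, Ea = 90.0 kJ mol⁻¹, ΔH = −13.0 kJ mol⁻¹)
    catalyst intermediate C → catalyst intermediate D (k = 0.0345 s⁻¹, Ea = 97.0 kJ mol⁻¹)
    catalyst intermediate D → free catalyst + target (k = 0.0330 s⁻¹, Ea = 90.0 kJ mol⁻¹)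
    target + by-product → side product (k = 4.52 × 10⁻⁴ M⁻¹ s⁻¹, Ea = 99.0 kJ mol⁻¹)
    (constants at 110 °C)

The second species I had assumed stands in the scheme as by-product. Green's simulated target and side product put τ at 1440 min, beside my 1280 min. The neighbour of green with 0.40 M of substrate, its equivalents, loadings and time held, stood at 32.0% target after 1.00 h. Scaling the north-east τ by c p and k gave 290 min there, hence a selectivity of 93.5%. That neighbour gave 92.9%, with 2.45% of side product.

(All runs were computed on assumed constants.)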